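**Plan**

1. Numbering: ring C carries C7–C8–C9 (C7 = aryl-bearing ring carbon, C9 = CH2OH); ring B carries C7'–C8'–C9' (C7' = benzylic CH2, C9' = ring OCH2); ring A carries the arylglycerol chain C7''–C8''–C9'', joined to ring B through C8''–O–C4'.
2. Retrosynthesis: after removal of two benzyl and two silyl groups, the C8–C8' bond and the C7'–C1' (ring B) bond are cut in one event, giving epoxy allyl ether 4 (fragment 1) and aryl bromide 14 (fragment 2). Fragment 1 is cut at the C7–O allyl ether and the oxirane; fragment 2 at C7''–C1'' (ring A) and at the C8''–O aryl ether.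
3. Enabling feature: the tetrahydrofuran has its oxygen between C7 and C9', a CH2OH on C8 and an ArCH2 on C8'. A C8 radical born from a temporary C8–C9 oxirane therefore sits in a 3-oxahex-5-enyl array (C8–C7–O–C9'–C8'=C7'), and the C7' radical left after ring closure is exactly where ring B must be attached.
4. Forward: fragment 1 in 3 steps from O-benzylvanillin; fragment 2 in 6 steps from methyl D-glycerate, 4-bromoguaiacol and the ring A aryl bromide; one step joins them and closes the tetrahydrofuran, the only non-aromatic ring and the last ring formed; two deprotections finish.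
5. Stereochemistry: C7 from a Sharpless kinetic resolution; C8 and C8' from the radical ring closure under control of C7; C8'' from methyl (R)-glycerate with Mitsunobu inversion; C7'' from a chelation-controlled ketone reduction directed by C8''.

Key step: step 10

Remark: compounds 1, 5, 7 and 10 are taken as catalogue compounds; 5 is also available by acid methanolysis of commercial methyl (R)-2,2-dimethyl-1,3-dioxolane-4-carboxylate.

**Route**

Step 1
Reactants: 1 4-(benzyloxy)-3-methoxybenzaldehyde
Product: 2 rac-1-[4-(benzyloxy)-3-methoxyphenyl]prop-2-en-1-ol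
Conditions: CH2=CHMgBr, THF, 0 °C; aq. NH4Cl
Reagents that add atoms: vinylmagnesium bromide, C=C[Mg]Br
Why: Grignard 1,2-addition to the aryl aldehyde should give the secondary allylic alcohol, and no stereocontrol is needed because the next step resolves the racemate.

Step 2
Reactants: 2 rac-1-[4-(benzyloxy)-3-methoxyphenyl]prop-2-en-1-ol
Product: 3 (R)-[4-(benzyloxy)-3-methoxyphenyl][(2S)-oxiran-2-yl]methanol
Conditions: Ti(OiPr)4 (0.2 equiv), D-(−)-diisopropyl tartrate (0.25 equiv), tBuOOH (0.55 equiv), 4 Å molecular sieves, CH2Cl2, −20 °C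
Reagents that add atoms: tert-butyl hydroperoxide, CC(C)(C)OO
Why: In this Sharpless kinetic resolution the D-(−)-tartrate catalyst should epoxidize the (S)-enantiomer of 2 much faster than the (R)-enantiomer and erythro-selectively, so that 3 carries the carbinol configuration that becomes C7 of the target (the descriptor changes to R only because the oxirane carbon outranks the aryl group), while unreacted (R)-2 is separated and the oxirane stereocenter is of no consequence because it later becomes a radical centre.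

Step 3
Reactants: 3 (R)-[4-(benzyloxy)-3-methoxyphenyl][(2S)-oxiran-2-yl]methanol
Product: 4 (2S)-2-[(R)-[4-(benzyloxy)-3-methoxyphenyl](prop-2-en-1-yloxy)methyl]oxirane
Conditions: NaH, allyl bromide, Bu4NI (cat.), THF, 0 °C
Reagents that add atoms: allyl bromide, C=CCBr
Why: In this Williamson ether synthesis the sodium alkoxide of 3 should be O-allylated by the reactive allylic bromide faster than it undergoes Payne rearrangement in an aprotic medium at 0 °C, and C7 is not touched.

Step 4
Reactants: 5 methyl (R)-2,3-dihydroxypropanoate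
Product: 6 methyl (R)-3-[(tert-butyldimethylsilyl)oxy]-2-hydroxypropanoate
Conditions: TBSCl (1.05 equiv), imidazole, CH2Cl2, 0 °C
Reagents that add atoms: tert-butyldimethylsilyl chloride, CC(C)(C)[Si](C)(C)Cl
Why: Silyl ether protection with the bulky silyl chloride should occur selectively at the primary hydroxyl of the 1,2-diol and leaves the stereocenter untouched.

Step 5
Reactants: 6 methyl (R)-3-[(tert-butyldimethylsilyl)oxy]-2-hydroxypropanoate; 7 4-bromo-2-methoxyphenol
Product: 8 methyl (S)-2-(4-bromo-2-methoxyphenoxy)-3-[(tert-butyldimethylsilyl)oxy]propanoate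
Conditions: PPh3, iPrO2CN=NCO2iPr, THF, 0 °C to rt
Reagents that add atoms: none
Why: Mitsunobu etherification of an α-hydroxy ester with a phenol should proceed by SN2 displacement of the oxyphosphonium group with clean inversion, which turns the (R)-carbinol of 6 into the (S)-configured aryl ether carbon that is C8'' of the target.

Step 6
Reactants: 8 methyl (S)-2-(4-bromo-2-methoxyphenoxy)-3-[(tert-butyldimethylsilyl)oxy]propanoate
Product: 9 (S)-2-(4-bromo-2-methoxyphenoxy)-3-[(tert-butyldimethylsilyl)oxy]-N-methoxy-N-methylpropanamide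
Conditions: MeNH(OMe)·HCl, iPrMgCl, THF, −20 °C
Reagents that add atoms: N,O-dimethylhydroxylamine hydrochloride, CNOC.Cl
Why: Weinreb amide formation by aminolysis of the only ester with the chloromagnesium amide should be fast at low temperature and is expected to leave the α-aryloxy stereocenter intact.

Step 7
Reactants: 9 (S)-2-(4-bromo-2-methoxyphenoxy)-3-[(tert-butyldimethylsilyl)oxy]-N-methoxy-N-methylpropanamide; 10 1-(benzyloxy)-4-bromo-2-methoxybenzene
Product: 12 (S)-1-[4-(benzyloxy)-3-methoxyphenyl]-2-(4-bromo-2-methoxyphenoxy)-3-[(tert-butyldimethylsilyl)oxy]propan-1-one, via arylmagnesium bromide 11 (not isolated)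
Conditions: 10, Mg, THF, 40 °C; then 9, THF, −10 to 0 °C; cold aq. NH4Cl
Reagents that add atoms: none
Why: In this Weinreb ketone synthesis the Grignard reagent 11 should add once to give a stable magnesium chelate that releases the ketone only on quench, which prevents over-addition and keeps the enolizable C8'' stereocenter out of basic medium, while the aryl bromide of 9 is inert to an arylmagnesium reagent without a catalyst.

Step 8
Reactants: 12 (S)-1-[4-(benzyloxy)-3-methoxyphenyl]-2-(4-bromo-2-methoxyphenoxy)-3-[(tert-butyldimethylsilyl)oxy]propan-1-one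
Product: 13 (1R,2S)-1-[4-(benzyloxy)-3-methoxyphenyl]-2-(4-bromo-2-methoxyphenoxy)-3-[(tert-butyldimethylsilyl)oxy]propan-1-ol
Conditions: Zn(BH4)2, Et2O, −20 °C
Reagents that add atoms: none
Why: In this chelation-controlled (Cram-chelate) hydride reduction zinc should bridge the ketone oxygen and the α-aryloxy oxygen, helped by the ortho-methoxy group of ring B, so that hydride attacks from the side of the small α-hydrogen and gives the erythro (anti) alcohol with (R)-configured C7''.

Step 9
Reactants: 13 (1R,2S)-1-[4-(benzyloxy)-3-methoxyphenyl]-2-(4-bromo-2-methoxyphenoxy)-3-[(tert-butyldimethylsilyl)oxy]propan-1-ol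
Product: 14 (1R,2S)-1-[4-(benzyloxy)-3-methoxyphenyl]-2-(4-bromo-2-methoxyphenoxy)-1,3-bis[(tert-butyldimethylsilyl)oxy]propane
Conditions: TBSOTf, 2,6-lutidine, CH2Cl2, −78 to 0 °C
Reagents that add atoms: tert-butyldimethylsilyl trifluoromethanesulfonate, CC(C)(C)[Si](C)(C)OS(=O)(=O)C(F)(F)F
Why: Silyl ether protection of the hindered secondary benzylic alcohol with the silyl triflate and a hindered base should be fast at low temperature, touches no stereocenter and masks the hydroxyl for the reductive coupling.

Step 10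
Reactants: 14 (1R,2S)-1-[4-(benzyloxy)-3-methoxyphenyl]-2-(4-bromo-2-methoxyphenoxy)-1,3-bis[(tert-butyldimethylsilyl)oxy]propane; 4 (2S)-2-[(R)-[4-(benzyloxy)-3-methoxyphenyl](prop-2-en-1-yloxy)methyl]oxirane (1.5 equiv)
Product: 15 [(2S,3R,4R)-2-[4-(benzyloxy)-3-methoxyphenyl]-4-[4-({(1R,2S)-1-[4-(benzyloxy)-3-methoxyphenyl]-1,3-bis[(tert-butyldimethylsilyl)oxy]propan-2-yl}oxy)-3-methoxybenzyl]oxolan-3-yl]methanol
Conditions: NiCl2(MeOCH2CH2OMe) (10 mol%), 2,2'-bipyridine (10 mol%), Cp2TiCl2 (20 mol%), Mn powder, Et3N·HCl, DMPU, rt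
Reagents that add atoms: none
Why: Proposed new method: trivalent titanium (Cp2TiCl, generated from Cp2TiCl2 and Mn) should open the oxirane of 4 homolytically at the more substituted C8–O bond, and the resulting C8 radical, which carries the titanium-bound CH2O group, should add to the internal carbon of the O-allyl group. The primary C7' radical formed in this way should be captured by the aryl nickel bromide complex that arises from oxidative addition of 14 to zerovalent nickel, and reductive elimination from the resulting trivalent nickel species should form the C7'–C1' bond, while Mn returns both metals to their low-valent states and Et3N·HCl protonates the titanium alkoxide to the C9 alcohol. The closest known reaction types are the titanocene-mediated reductive epoxide opening with 5-exo cyclization onto an olefin (used for furan-type lignans), the nickel and titanocene co-catalysed cross-electrophile arylation of epoxides by aryl bromides at the more substituted carbon, and the nickel-catalysed reductive cyclization–arylation of alkenyl halides; the step merges them and has not been shown as one cascade on epoxy allyl ethers. The tetrahydrofuran is closed by a 5-exo-trig radical cyclization that forms the C8–C8' bond. Both new stereocenters are set in this irreversible ring closure by the C7 stereocenter: in the chair-like transition state the C7 aryl group is pseudo-equatorial, the CH2O[Ti] group on the radical carbon lies anti to it (7,8-trans) and the alkene terminus lies cis to the CH2O[Ti] group (8,8'-cis), which is the (7S,8R,8'R) array, and nickel acts only afterwards on the achiral C7' radical. The step needs the C8 radical to cyclize before any metal captures it and the oxirane to open at C8 and not at C9; the first is secured by the 3-oxahex-5-enyl array C8–C7–O–C9'–C8'=C7' of 4, whose unimolecular ring closure should outrun bimolecular trapping at catalyst concentrations, and the second by the preference of titanocene for the more substituted, here secondary, radical.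

Step 11
Reactants: 15 [(2S,3R,4R)-2-[4-(benzyloxy)-3-methoxyphenyl]-4-[4-({(1R,2S)-1-[4-(benzyloxy)-3-methoxyphenyl]-1,3-bis[(tert-butyldimethylsilyl)oxy]propan-2-yl}oxy)-3-methoxybenzyl]oxolan-3-yl]methanol
Product: 16 (1R,2S)-1-[4-(benzyloxy)-3-methoxyphenyl]-2-[4-({(3R,4R,5S)-5-[4-(benzyloxy)-3-methoxyphenyl]-4-(hydroxymethyl)oxolan-3-yl}methyl)-2-methoxyphenoxy]propane-1,3-diol
Conditions: Bu4NF, AcOH, THF, 0 °C to rt
Reagents that add atoms: none
Why: Fluoride-mediated desilylation should cleave both silyl ethers, the acetic acid buffer keeps strongly basic alkoxides away from the benzylic positions, and the benzyl ethers and all stereocenters are unaffected.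

Step 12
Reactants: 16 (1R,2S)-1-[4-(benzyloxy)-3-methoxyphenyl]-2-[4-({(3R,4R,5S)-5-[4-(benzyloxy)-3-methoxyphenyl]-4-(hydroxymethyl)oxolan-3-yl}methyl)-2-methoxyphenoxy]propane-1,3-diol
Product: 17 (1R,2S)-1-(4-hydroxy-3-methoxyphenyl)-2-[4-({(3R,4R,5S)-5-(4-hydroxy-3-methoxyphenyl)-4-(hydroxymethyl)oxolan-3-yl}methyl)-2-methoxyphenoxy]propane-1,3-diol (CNP0158473.3)
Conditions: H2 (1 atm), 10% Pd/C, EtOAc, rt, stopped when 16 is consumed
Reagents that add atoms: none
Why: Catalytic hydrogenolysis (O-debenzylation) of the two aryl benzyl ethers should be much faster in a neutral solvent than hydrogenolysis of the benzylic C7–O bond of the tetrahydrofuran or of the C7'' benzylic alcohol, so that the target is released with all five stereocenters intact.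

**Compound list**

1 | 4-(benzyloxy)-3-methoxybenzaldehyde | COc1cc(C=O)ccc1OCc1ccccc1 | starting material
2 | rac-1-[4-(benzyloxy)-3-methoxyphenyl]prop-2-en-1-ol | C=CC(O)c1ccc(OCc2ccccc2)c(OC)c1 | intermediate
3 | (R)-[4-(benzyloxy)-3-methoxyphenyl][(2S)-oxiran-2-yl]methanol | O[C@H](c1ccc(OCc2ccccc2)c(OC)c1)[C@@H]1CO1 | intermediate
4 | (2S)-2-[(R)-[4-(benzyloxy)-3-methoxyphenyl](prop-2-en-1-yloxy)methyl]oxirane | C=CCO[C@H](c1ccc(OCc2ccccc2)c(OC)c1)[C@@H]1CO1 | intermediate
5 | methyl (R)-2,3-dihydroxypropanoate | COC(=O)[C@@H](CO)O | starting material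
6 | methyl (R)-3-[(tert-butyldimethylsilyl)oxy]-2-hydroxypropanoate | COC(=O)[C@@H](CO[Si](C)(C)C(C)(C)C)O | intermediate
7 | 4-bromo-2-methoxyphenol | COc1cc(Br)ccc1O | starting material
8 | methyl (S)-2-(4-bromo-2-methoxyphenoxy)-3-[(tert-butyldimethylsilyl)oxy]propanoate | COC(=O)[C@H](CO[Si](C)(C)C(C)(C)C)Oc1ccc(Br)cc1OC | intermediate
9 | (S)-2-(4-bromo-2-methoxyphenoxy)-3-[(tert-butyldimethylsilyl)oxy]-N-methoxy-N-methylpropanamide | CON(C)C(=O)[C@H](CO[Si](C)(C)C(C)(C)C)Oc1ccc(Br)cc1OC | intermediate
10 | 1-(benzyloxy)-4-bromo-2-methoxybenzene | COc1cc(Br)ccc1OCc1ccccc1 | starting material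
11 | [4-(benzyloxy)-3-methoxyphenyl]magnesium bromide | COc1cc([Mg]Br)ccc1OCc1ccccc1 | intermediate
12 | (S)-1-[4-(benzyloxy)-3-methoxyphenyl]-2-(4-bromo-2-methoxyphenoxy)-3-[(tert-butyldimethylsilyl)oxy]propan-1-one | COc1cc(C(=O)[C@H](CO[Si](C)(C)C(C)(C)C)Oc2ccc(Br)cc2OC)ccc1OCc1ccccc1 | intermediate
13 | (1R,2S)-1-[4-(benzyloxy)-3-methoxyphenyl]-2-(4-bromo-2-methoxyphenoxy)-3-[(tert-butyldimethylsilyl)oxy]propan-1-ol | COc1cc([C@@H](O)[C@H](CO[Si](C)(C)C(C)(C)C)Oc2ccc(Br)cc2OC)ccc1OCc1ccccc1 | intermediate
14 | (1R,2S)-1-[4-(benzyloxy)-3-methoxyphenyl]-2-(4-bromo-2-methoxyphenoxy)-1,3-bis[(tert-butyldimethylsilyl)oxy]propane | COc1cc([C@@H](O[Si](C)(C)C(C)(C)C)[C@H](CO[Si](C)(C)C(C)(C)C)Oc2ccc(Br)cc2OC)ccc1OCc1ccccc1 | intermediate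
15 | [(2S,3R,4R)-2-[4-(benzyloxy)-3-methoxyphenyl]-4-[4-({(1R,2S)-1-[4-(benzyloxy)-3-methoxyphenyl]-1,3-bis[(tert-butyldimethylsilyl)oxy]propan-2-yl}oxy)-3-methoxybenzyl]oxolan-3-yl]methanol | COc1cc([C@@H](O[Si](C)(C)C(C)(C)C)[C@H](CO[Si](C)(C)C(C)(C)C)Oc2ccc(C[C@H]3CO[C@H](c4ccc(OCc5ccccc5)c(OC)c4)[C@H]3CO)cc2OC)ccc1OCc1ccccc1 | intermediate
16 | (1R,2S)-1-[4-(benzyloxy)-3-methoxyphenyl]-2-[4-({(3R,4R,5S)-5-[4-(benzyloxy)-3-methoxyphenyl]-4-(hydroxymethyl)oxolan-3-yl}methyl)-2-methoxyphenoxy]propane-1,3-diol | COc1cc([C@@H](O)[C@H](CO)Oc2ccc(C[C@H]3CO[C@H](c4ccc(OCc5ccccc5)c(OC)c4)[C@H]3CO)cc2OC)ccc1OCc1ccccc1 | intermediate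
17 | (1R,2S)-1-(4-hydroxy-3-methoxyphenyl)-2-[4-({(3R,4R,5S)-5-(4-hydroxy-3-methoxyphenyl)-4-(hydroxymethyl)oxolan-3-yl}methyl)-2-methoxyphenoxy]propane-1,3-diol | COc1cc([C@@H](O)[C@H](CO)Oc2ccc(C[C@H]3CO[C@H](c4ccc(O)c(OC)c4)[C@H]3CO)cc2OC)ccc1O | target

**Summary**

Total step count: 12.
Longest linear sequence: 9 steps (steps 4 to 12, from 5).

**Steps most likely to fail**

Step 10 (proposed new method). The C8 or C7' radical may be captured or reduced before both carbon–carbon bonds are formed, the aryl bromide may be hydrodebrominated or homocoupled, and stereocontrol at C8' in the ring closure may be incomplete. The fallback closes the ring by the known titanocene-mediated epoxy-olefin radical cyclization on a cinnamyl ether and sets out from 14. A Heck reaction with methyl acrylate (Pd(OAc)2, P(o-tol)3, Et3N, DMF, 100 °C) should give the methyl (E)-cinnamate F1. Reduction with iBu2AlH (CH2Cl2, −78 °C) should give the (E)-cinnamyl alcohol F2, and CBr4/PPh3 (CH2Cl2, 0 °C) the cinnamyl bromide F3. Williamson etherification of the sodium alkoxide of 3 with F3 (NaH, THF, 0 °C) should give the epoxy cinnamyl ether F4. Stoichiometric Cp2TiCl (from Cp2TiCl2 and Zn dust, THF, rt, then dilute aqueous acid) should open the oxirane at C8, cyclize 5-exo onto the styrene-type double bond and reduce the benzylic C7' radical to CH2. This returns to the route at 15.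

Step 8. Facial selectivity may be poor if the weakly basic aryl ether oxygen does not hold zinc in a chelate, so that open-chain (Felkin–Anh) attack competes. The fallback sets out from 12 and turns the competing pathway into the planned one. Reduction with the bulky, non-chelating LiBH(sBu)3 (THF, −78 °C) should give the threo alcohol F5. Mitsunobu inversion at C7'' with 4-nitrobenzoic acid (PPh3, iPrO2CN=NCO2iPr, toluene, 0 °C) should give the erythro 4-nitrobenzoate F6. Methanolysis (K2CO3, MeOH, rt) returns to the route at 13.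

Step 2. Rate discrimination between the enantiomers may be insufficient for this terminal vinyl carbinol, and the Lewis-acidic titanium medium may open the electron-rich benzylic epoxy alcohol. The fallback separates resolution from epoxidation and sets out from 2. Acylation with vinyl acetate catalysed by immobilised Candida antarctica lipase B (tBuOMe, 30 °C) should esterify the (R)-enantiomer to the (R)-acetate F7 and leave the (S)-allylic alcohol F8. Hydroxyl-directed epoxidation of F8 (VO(acac)2, tBuOOH, CH2Cl2, 0 °C) should give 3 together with its oxirane epimer F9. Because the oxirane carbon becomes the planar C8 radical in step 10, both epimers converge on 15, and the mixture re-enters the route at 3.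

**Further compounds**

F1 | step 10 | methyl (E)-3-[4-({(1R,2S)-1-[4-(benzyloxy)-3-methoxyphenyl]-1,3-bis[(tert-butyldimethylsilyl)oxy]propan-2-yl}oxy)-3-methoxyphenyl]prop-2-enoate | COc1cc([C@@H](O[Si](C)(C)C(C)(C)C)[C@H](CO[Si](C)(C)C(C)(C)C)Oc2ccc(/C=C/C(=O)OC)cc2OC)ccc1OCc1ccccc1
F2 | step 10 | (E)-3-[4-({(1R,2S)-1-[4-(benzyloxy)-3-methoxyphenyl]-1,3-bis[(tert-butyldimethylsilyl)oxy]propan-2-yl}oxy)-3-methoxyphenyl]prop-2-en-1-ol | COc1cc([C@@H](O[Si](C)(C)C(C)(C)C)[C@H](CO[Si](C)(C)C(C)(C)C)Oc2ccc(/C=C/CO)cc2OC)ccc1OCc1ccccc1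
F3 | step 10 | (1R,2S)-1-[4-(benzyloxy)-3-methoxyphenyl]-2-{4-[(E)-3-bromoprop-1-en-1-yl]-2-methoxyphenoxy}-1,3-bis[(tert-butyldimethylsilyl)oxy]propane | COc1cc([C@@H](O[Si](C)(C)C(C)(C)C)[C@H](CO[Si](C)(C)C(C)(C)C)Oc2ccc(/C=C/CBr)cc2OC)ccc1OCc1ccccc1
F4 | step 10 | (2S)-2-[(R)-[4-(benzyloxy)-3-methoxyphenyl]({(E)-3-[4-({(1R,2S)-1-[4-(benzyloxy)-3-methoxyphenyl]-1,3-bis[(tert-butyldimethylsilyl)oxy]propan-2-yl}oxy)-3-methoxyphenyl]prop-2-en-1-yl}oxy)methyl]oxirane | COc1cc([C@@H](O[Si](C)(C)C(C)(C)C)[C@H](CO[Si](C)(C)C(C)(C)C)Oc2ccc(/C=C/CO[C@H](c3ccc(OCc4ccccc4)c(OC)c3)[C@@H]3CO3)cc2OC)ccc1OCc1ccccc1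
F5 | step 8 | (1S,2S)-1-[4-(benzyloxy)-3-methoxyphenyl]-2-(4-bromo-2-methoxyphenoxy)-3-[(tert-butyldimethylsilyl)oxy]propan-1-ol | COc1cc([C@H](O)[C@H](CO[Si](C)(C)C(C)(C)C)Oc2ccc(Br)cc2OC)ccc1OCc1ccccc1
F6 | step 8 | (1R,2S)-1-[4-(benzyloxy)-3-methoxyphenyl]-2-(4-bromo-2-methoxyphenoxy)-3-[(tert-butyldimethylsilyl)oxy]propyl 4-nitrobenzoate | COc1cc([C@@H](OC(=O)c3ccc(cc3)[N+](=O)[O-])[C@H](CO[Si](C)(C)C(C)(C)C)Oc2ccc(Br)cc2OC)ccc1OCc1ccccc1
F7 | step 2 | (R)-1-[4-(benzyloxy)-3-methoxyphenyl]prop-2-en-1-yl acetate | CC(=O)O[C@@H](c1ccc(OCc2ccccc2)c(OC)c1)C=C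
F8 | step 2 | (S)-1-[4-(benzyloxy)-3-methoxyphenyl]prop-2-en-1-ol | O[C@H](c1ccc(OCc2ccccc2)c(OC)c1)C=C
F9 | step 2 | (R)-[4-(benzyloxy)-3-methoxyphenyl][(2R)-oxiran-2-yl]methanol | O[C@H](c1ccc(OCc2ccccc2)c(OC)c1)[C@H]1CO1
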